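**Retrosynthetic overview**
1. The only ring to be made is the 18-membered macrocycle; rings A (the ring with OH para to the ether oxygen), B (para-phenylene), C (catechol-type ring) and D (meta-phenylene) are bought as benzenes. The macrocycle is opened at the CH2–CH2 bridge between rings A and B, whose two carbons are traced back to two formyl carbons joined by an intramolecular reductive carbonyl (McMurry) coupling and then saturated.
2. Enabling feature: each bridge carbon sits on a ring carbon ortho (ring A) or para (ring B) to a diaryl ether oxygen. As CHO groups these two carbons first activate two fluoroarenes for the SNAr reactions that build both diaryl ethers, and then serve as the two like-polarity (electrophilic) partners of the ketyl coupling. Everything else in the precursor (aryl ethers, the saturated C–D bridge) is inert to low-valent titanium.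
3. The C–D bibenzyl comes from a Sonogashira coupling of a ring C bromide with 3-ethynylphenol and a chemoselective alkyne hydrogenation; the two phenols to be arylated are differentiated simply by the order of events.
4. Order: ether O–B (SNAr), C–D link, ether O–A (SNAr), macrocycle (McMurry), then alkene hydrogenation and BBr3 demethylation.

Key step: step 5

Remark on the chemistry: the target has no stereocentre; macrocyclic stilbene 11 is assumed to form as an E/Z mixture that is carried on unseparated, since step 6 saturates the double bond.

**Step 1**
Reactants: 1 5-bromo-2-methoxyphenol; 2 4-fluorobenzaldehyde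
Product: 3 4-(5-bromo-2-methoxyphenoxy)benzaldehyde
Conditions: K2CO3, DMF, 120 °C
Reagents that add atoms: none
Why: Nucleophilic aromatic substitution (SNAr), in which the para-formyl group activates the C–F bond of 2 towards the phenoxide of 1 while the aryl bromide stays untouched in the absence of a metal catalyst.

**Step 2**
Reactants: 3 4-(5-bromo-2-methoxyphenoxy)benzaldehyde; 4 3-ethynylphenol
Product: 5 4-{5-[(3-hydroxyphenyl)ethynyl]-2-methoxyphenoxy}benzaldehyde
Conditions: PdCl2(PPh3)2 (cat.), CuI (cat.), Et3N, DMF, 80 °C, degassed
Reagents that add atoms: none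
Why: Sonogashira coupling of the terminal alkyne of 4 with the only C–Br bond of 3, the free phenol and the aldehyde being tolerated under the amine base.

**Step 3**
Reactants: 5 4-{5-[(3-hydroxyphenyl)ethynyl]-2-methoxyphenoxy}benzaldehyde
Product: 7 4-{5-[2-(3-hydroxyphenyl)ethyl]-2-methoxyphenoxy}benzaldehyde, via Z-stilbene 6 (not isolated)
Conditions: H2 (1 atm), 10% Pd/C, Ph2S (cat.), EtOAc, rt
Reagents that add atoms: none
Why: Heterogeneous catalytic hydrogenation takes the diarylalkyne by syn addition through Z-stilbene 6 to the bibenzyl, while diphenyl sulfide tempers the palladium surface so that the aromatic aldehyde should not be reduced.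

**Step 4**
Reactants: 7 4-{5-[2-(3-hydroxyphenyl)ethyl]-2-methoxyphenoxy}benzaldehyde; 8 2-fluoro-5-methoxybenzaldehyde
Product: 9 2-(3-{2-[3-(4-formylphenoxy)-4-methoxyphenyl]ethyl}phenoxy)-5-methoxybenzaldehyde
Conditions: K2CO3, DMA, 150 °C, N2, 8 in excess
Reagents that add atoms: none
Why: SNAr in which the ortho-formyl group of 8 activates the C–F bond towards the phenoxide of 7 (the para-methoxy group slows the substitution, hence the higher temperature), and the aldehyde so introduced is the second coupling handle.

**Step 5**
Reactants: 9 2-(3-{2-[3-(4-formylphenoxy)-4-methoxyphenyl]ethyl}phenoxy)-5-methoxybenzaldehyde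
Product: 11 macrocyclic stilbene dimethyl ether (E/Z mixture), via titanium pinacolate 10 (not isolated)
Conditions: TiCl4, Zn dust, pyridine, THF, reflux; 9 added by syringe pump over about 20 h (final concentration about 2 mM); aq. K2CO3 work-up
Reagents that add atoms: none
Why: Intramolecular McMurry coupling: low-valent titanium generated from TiCl4 and Zn transfers one electron to each formyl group, the two titanium-bound ketyl radicals (two carbons of the same, originally electrophilic, polarity) recombine to the C–C bond of titanium pinacolate 10, and twofold C–O cleavage on the oxophilic titanium then delivers stilbene 11. The closest known reaction type is the reductive carbonyl macrocyclisation of aromatic dialdehydes to cyclic stilbenes and cyclophanes, which is established for macrocyclic bis(bibenzyl) skeletons. The 18-membered ring is closed by radical–radical recombination of the two chain termini held on titanium (a macrocyclisation, not a polar exo or endo attack). The two carbinol stereocentres of 10 form without control and are erased in the same operation, and the E/Z geometry of 11 is irrelevant because step 6 saturates the double bond. The selectivity needed is intra- over intermolecular coupling, secured by slow addition into a large excess of reagent and by the ortho-linked ring A and meta-linked ring D, which fold the chain so that the two formyl groups can meet. Chemoselectivity rests on the substrate itself, since aryl methyl ethers, diaryl ethers and the saturated C–D bridge are inert to low-valent titanium.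

**Step 6**
Reactants: 11 macrocyclic stilbene dimethyl ether (E/Z mixture)
Product: 12 macrocyclic bis(bibenzyl) dimethyl ether (di-O-methyl ether of the target)
Conditions: H2 (1 atm), 10% Pd/C, EtOAc/EtOH, rt
Reagents that add atoms: none
Why: Catalytic hydrogenation of the stilbene C=C over Pd/C, in which both geometric isomers converge on one product and the diaryl and aryl methyl ethers are stable.

**Step 7**
Reactants: 12 macrocyclic bis(bibenzyl) dimethyl ether
Product: 14 CNP0135015.0 (macrocyclic bis(bibenzyl) diphenol, target), via bis(dibromoboryl) ether 13 (not isolated)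
Conditions: BBr3 (excess), CH2Cl2, −78 °C to rt; then ice/H2O
Reagents that add atoms: none
Why: Lewis acid ether cleavage, in which BBr3 binds each methoxy oxygen and bromide removes the methyl group by SN2 attack to give bis(dibromoboryl) ether 13, hydrolysed on work-up, whereas the diaryl ethers offer no sp3 carbon and survive.

**Compound list**
1 | 5-bromo-2-methoxyphenol | COc1ccc(Br)cc1O | starting material
2 | 4-fluorobenzaldehyde | O=Cc1ccc(F)cc1 | starting material
3 | 4-(5-bromo-2-methoxyphenoxy)benzaldehyde | COc1ccc(Br)cc1Oc1ccc(C=O)cc1 | intermediate
4 | 3-ethynylphenol | C#Cc1cccc(O)c1 | starting material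
5 | 4-{5-[(3-hydroxyphenyl)ethynyl]-2-methoxyphenoxy}benzaldehyde | COc1ccc(C#Cc2cccc(O)c2)cc1Oc1ccc(C=O)cc1 | intermediate
6 | 4-{5-[(Z)-2-(3-hydroxyphenyl)ethenyl]-2-methoxyphenoxy}benzaldehyde (Z-stilbene, not isolated) | COc1ccc(/C=C\c2cccc(O)c2)cc1Oc1ccc(C=O)cc1 | intermediate
7 | 4-{5-[2-(3-hydroxyphenyl)ethyl]-2-methoxyphenoxy}benzaldehyde | COc1ccc(CCc2cccc(O)c2)cc1Oc1ccc(C=O)cc1 | intermediate
8 | 2-fluoro-5-methoxybenzaldehyde | COc1ccc(F)c(C=O)c1 | starting material
9 | 2-(3-{2-[3-(4-formylphenoxy)-4-methoxyphenyl]ethyl}phenoxy)-5-methoxybenzaldehyde | COc1ccc(Oc2cccc(CCc3ccc(OC)c(Oc4ccc(C=O)cc4)c3)c2)c(C=O)c1 | intermediate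
10 | macrocyclic titanium pinacolate (titanium-bound in the flask, drawn as the parent 1,2-diol; mixture of diastereomers at the two carbinol carbons, not isolated) | COc1ccc2c(c1)C(O)C(O)c1ccc(cc1)Oc1cc(ccc1OC)CCc1cccc(c1)O2 | intermediate
11 | macrocyclic stilbene dimethyl ether (E/Z mixture at the new C=C, geometry left open) | COc1ccc2c(c1)C=Cc1ccc(cc1)Oc1cc(ccc1OC)CCc1cccc(c1)O2 | intermediate
12 | macrocyclic bis(bibenzyl) dimethyl ether | COc1ccc2c(c1)CCc1ccc(cc1)Oc1cc(ccc1OC)CCc1cccc(c1)O2 | intermediate
13 | bis(dibromoboryl) ether of the target (not isolated) | BrB(Br)Oc1ccc2c(c1)CCc1ccc(cc1)Oc1cc(ccc1OB(Br)Br)CCc1cccc(c1)O2 | intermediate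
14 | CNP0135015.0 (no stereocentre) | Oc1ccc2c(c1)CCc1ccc(cc1)Oc1cc(ccc1O)CCc1cccc(c1)O2 | target

**Step count and risks**
Total step count: 7. Longest linear sequence: 7 steps (from 1 and 2 to 14; 4 and 8 are bought).

Steps most likely to fail:

Step 5 (macrocyclisation). Intermolecular ketyl coupling to oligomers may outrun the ring closure, or the reaction may stall at the pinacol stage. Fallback, from dialdehyde 9: NaBH4 (MeOH/THF, 0 °C) should give the bis(hydroxymethyl) compound F1. PBr3 (CH2Cl2, 0 °C) should convert it into the bis(bromomethyl) compound F2. An intramolecular Wurtz coupling (Na, tetraphenylethene, THF, high dilution) would then join the same two benzylic carbons directly at the CH2–CH2 level. This returns to the route at compound 12, bypassing steps 5 and 6.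

Step 4 (second ether). Fluoride displacement on the ring deactivated by the para-methoxy group may be slow enough that aryloxide exchange at the 4-aryloxybenzaldehyde unit and base-induced loss of aldehyde compete. Fallback, from phenol 7: a copper-catalysed Ullmann etherification with commercial 2-bromo-5-methoxybenzaldehyde (CuI, N,N-dimethylglycine, Cs2CO3, dioxane, 100 °C). Its C–Br activation does not depend on SNAr activation and it runs at lower temperature. It returns to the route at compound 9; no new compound is made on the way (F0).

Step 3 (chemoselective hydrogenation). The formyl group may be over-reduced to hydroxymethyl or methyl, or the reduction may stall at the stilbene stage if the catalyst is over-poisoned. Fallback, from alkyne 5: acetalisation (ethylene glycol, TsOH, toluene, Dean–Stark) should give the dioxolane-protected alkyne F3. Unpoisoned hydrogenation (H2, Pd/C, EtOAc) should give the dioxolane-protected bibenzyl F4. Aqueous HCl in THF would release the aldehyde and return to the route at compound 7.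

**Further compounds**
F1 | step 5 | {2-[3-(2-{3-[4-(hydroxymethyl)phenoxy]-4-methoxyphenyl}ethyl)phenoxy]-5-methoxyphenyl}methanol | COc1ccc(Oc2cccc(CCc3ccc(OC)c(Oc4ccc(CO)cc4)c3)c2)c(CO)c1
F2 | step 5 | 2-(bromomethyl)-1-[3-(2-{3-[4-(bromomethyl)phenoxy]-4-methoxyphenyl}ethyl)phenoxy]-4-methoxybenzene | COc1ccc(Oc2cccc(CCc3ccc(OC)c(Oc4ccc(CBr)cc4)c3)c2)c(CBr)c1
F0 | step 4 | none | none
F3 | step 3 | 3-({3-[4-(1,3-dioxolan-2-yl)phenoxy]-4-methoxyphenyl}ethynyl)phenol | COc1ccc(C#Cc2cccc(O)c2)cc1Oc1ccc(C2OCCO2)cc1
F4 | step 3 | 3-(2-{3-[4-(1,3-dioxolan-2-yl)phenoxy]-4-methoxyphenyl}ethyl)phenol | COc1ccc(CCc2cccc(O)c2)cc1Oc1ccc(C2OCCO2)cc1
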